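**Plan**

1. Retrosynthesis of 15 (3,4,6-tribromo-5-methylbenzene-1,2-diol): the C3–Br and C4–Br bonds are cut first (late aromatic bromination), leaving 3-bromo-4-methylcatechol 12. Its ring run C(Me)–C(Br)–C(OH)–C(OH) maps onto cyclotene: the methyl-bearing alkene carbon, the enol carbon and the ketone carbon are all there, and only the C–Br carbon between the methyl-bearing and the first oxygenated carbon is missing.
2. 12 is traced back through its mono(2-hydroxyethyl) ether 10 to the isomeric keto ketal 8, which already stands at the catechol oxidation level.
3. Key cut: the C(Br) ring carbon of 8 is excised together with both of its ring C–C bonds (to the carbonyl carbon and to the methyl-bearing carbon), leaving the five-membered enol ether 5 and CBr2 from bromoform.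
4. Forward: cyclotene 1 → methyl enol ether 3 → dioxolane 5 (five-membered carbocycle) → six-membered ring by dibromocarbene addition and cyclopropane opening (8) → aromatic ring by acid isomerisation (10) → ether cleavage (12) → dibromination (15).
5. Stereochemistry: the target has no stereocentre. The only stereocentres on the way are the cis-fused bridgeheads of the transient, racemic cyclopropane 7, and they are erased in the same step.

Key step: step 3

**Route**

Step 1
Reactants: 1 cyclotene (2-hydroxy-3-methylcyclopent-2-en-1-one); 2 iodomethane
Product: 3 2-methoxy-3-methylcyclopent-2-en-1-one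
Conditions: MeI, K2CO3, acetone, reflux
Reagents that add atoms: iodomethane, CI
Why: Williamson-type O-alkylation of the acidic diosphenol enol, whose potassium salt in acetone should alkylate on oxygen and thereby fix the methoxy group on the carbon next to the methyl-bearing carbon.

Step 2
Reactants: 3 2-methoxy-3-methylcyclopent-2-en-1-one; 4 1,2-bis(trimethylsilyloxy)ethane
Product: 5 6-methoxy-7-methyl-1,4-dioxaspiro[4.4]non-6-ene
Conditions: (Me3SiOCH2)2 (1.5 equiv), Me3SiOTf (0.05 equiv), CH2Cl2, −78 to −20 °C; pyridine quench, aq. NaHCO3
Reagents that add atoms: 1,2-bis(trimethylsilyloxy)ethane, C[Si](C)(C)OCCO[Si](C)(C)C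
Why: Noyori ketalisation, which is aprotic and cold, is driven by formation of hexamethyldisiloxane and should ketalise the enone carbonyl without moving the double bond or hydrolysing the enol ether.

Step 3
Reactants: 5 6-methoxy-7-methyl-1,4-dioxaspiro[4.4]non-6-ene; 6 bromoform
Product: 8 7-bromo-8-methyl-1,4-dioxaspiro[4.5]dec-7-en-6-one, via 6,6-dibromo-1-methoxy-5-methylspiro[bicyclo[3.1.0]hexane-2,2'-[1,3]dioxolane] 7 (not isolated)
Conditions: CHBr3 (1.5 equiv), KOtBu (2.0 equiv), pentane, −30 to 0 °C; then THF–H2O, NaOAc–AcOH buffer (pH 5), 25 °C
Reagents that add atoms: bromoform, BrC(Br)Br; water, O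
Why: KOtBu deprotonates CHBr3 and α-elimination of bromide gives singlet CBr2, which adds in a concerted (2+1) cheletropic step to the C6=C7 enol ether of 5; cyclopropane 7 then undergoes a disrotatory two-electron electrocyclic opening in which the endo bromide leaves (Woodward–Hoffmann–DePuy rule) and the methoxy oxygen stabilises the 2-bromoallyl cation as an oxocarbenium ion, which the buffered water converts via a hemiketal into the ketone with loss of methanol. The closest known reaction type is the dihalocarbene ring enlargement of cyclic alkyl and silyl enol ethers to 2-halocycloalk-2-enones. The six-membered ring is not formed by cyclisation but by enlargement of the five-membered ring: the carbene carbon makes two ring C–C bonds (to C6 and C7) while the old C6–C7 bond breaks, so the inserted carbon arrives with its bromine in place. No stereocentre is created in 8; the two bridgehead centres of 7 can only be cis and both become trigonal on opening. The step needs site selectivity, which is secured because the ketal leaves the enol ether as the only C=C and, by removing conjugation with the carbonyl, keeps it nucleophilic enough for the electrophilic carbene, and it needs the acyclic oxocarbenium ion to be hydrolysed without loss of the dioxolane, which the pH 5 buffer and the deactivation of the ketal by the newly formed neighbouring carbonyl should ensure.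

Step 4
Reactants: 8 7-bromo-8-methyl-1,4-dioxaspiro[4.5]dec-7-en-6-one
Product: 10 2-bromo-6-(2-hydroxyethoxy)-3-methylphenol, via 2-bromo-6-(2-hydroxyethoxy)-3-methylcyclohexa-2,5-dien-1-one 9 (not isolated)
Conditions: TsOH (anhydrous, 0.1 equiv), toluene, 80 °C
Reagents that add atoms: none
Why: Acid-catalysed ketal-to-enol-ether elimination opens the dioxolane to the cross-conjugated dienone 9, the keto tautomer of a phenol, which aromatises by proton shift (the known aromatisation of dihydroquinone monoketals to mono-ethers); without water, hydrolysis cannot compete, so the glycol is deliberately kept as an aryl ether and no oxidant is needed.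

Step 5
Reactants: 10 2-bromo-6-(2-hydroxyethoxy)-3-methylphenol
Product: 12 3-bromo-4-methylbenzene-1,2-diol, via 2,4-dibromo-5-methyl-1,3,2-benzodioxaborole 11 (not isolated)
Conditions: BBr3 (3 equiv), CH2Cl2, −78 to 25 °C; then H2O, 0 °C
Reagents that add atoms: none
Why: BBr3 dealkylation of an aryl alkyl ether, in which boron binds the ether oxygen and bromide attacks the primary CH2 in an SN2 step, should leave the aryl C–O and aryl C–Br bonds untouched and give the cyclic borate 11, which water hydrolyses to the catechol.

Step 6
Reactants: 12 3-bromo-4-methylbenzene-1,2-diol; 13 bromine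
Product: 15 3,4,6-tribromo-5-methylbenzene-1,2-diol, via 3,5-dibromo-4-methylbenzene-1,2-diol 14 (not isolated)
Conditions: Br2 (2.2 equiv), AcOH, 20 °C
Reagents that add atoms: bromine, BrBr
Why: Electrophilic aromatic bromination of a catechol in glacial acetic acid should fill both free ring positions, first the one para to a hydroxyl and then the one ortho to the other hydroxyl.

**Compound list**

1 | cyclotene (2-hydroxy-3-methylcyclopent-2-en-1-one) | CC1=C(O)C(=O)CC1 | starting material
2 | iodomethane | CI | starting material
3 | 2-methoxy-3-methylcyclopent-2-en-1-one | COC1=C(C)CCC1=O | intermediate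
4 | 1,2-bis(trimethylsilyloxy)ethane | C[Si](C)(C)OCCO[Si](C)(C)C | starting material
5 | 6-methoxy-7-methyl-1,4-dioxaspiro[4.4]non-6-ene | COC1=C(C)CCC12OCCO2 | intermediate
6 | bromoform | BrC(Br)Br | starting material
7 | 6,6-dibromo-1-methoxy-5-methylspiro[bicyclo[3.1.0]hexane-2,2'-[1,3]dioxolane] (racemic, cis-fused; one enantiomer drawn; not isolated) | CO[C@]12C(Br)(Br)[C@@]1(C)CCC23OCCO3 | intermediate
8 | 7-bromo-8-methyl-1,4-dioxaspiro[4.5]dec-7-en-6-one | CC1=C(Br)C(=O)C2(CC1)OCCO2 | intermediate
9 | 2-bromo-6-(2-hydroxyethoxy)-3-methylcyclohexa-2,5-dien-1-one (not isolated) | CC1=C(Br)C(=O)C(OCCO)=CC1 | intermediate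
10 | 2-bromo-6-(2-hydroxyethoxy)-3-methylphenol | Cc1ccc(OCCO)c(O)c1Br | intermediate
11 | 2,4-dibromo-5-methyl-1,3,2-benzodioxaborole (not isolated) | Cc1ccc2OB(Br)Oc2c1Br | intermediate
12 | 3-bromo-4-methylbenzene-1,2-diol | Cc1ccc(O)c(O)c1Br | intermediate
13 | bromine | BrBr | starting material
14 | 3,5-dibromo-4-methylbenzene-1,2-diol (not isolated) | Cc1c(Br)cc(O)c(O)c1Br | intermediate
15 | 3,4,6-tribromo-5-methylbenzene-1,2-diol | Cc1c(Br)c(O)c(O)c(Br)c1Br | target

**Step count**

Total steps: 6. Longest linear sequence: 6 steps (1 → 15).

**Steps most likely to fail**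

Step 3 (key step) is the most exposed. Carbene addition to the shielded tetrasubstituted alkene may be slower than the consumption of CHBr3 by KOtBu. After the cyclopropane opens, proton loss from the oxocarbenium ion may compete with hydrolysis and give a bromodienol ether that takes up a second carbene. The buffered hydrolysis may also take the dioxolane with it. The fallback changes the group on the enol oxygen to silicon, so that the enone is released by Si–O cleavage and not by hydrolysis, which is the established silyl enol ether version of the same ring enlargement. It sets out from 1. Ethylene glycol and TsOH in benzene with azeotropic removal of water should ketalise the carbonyl remote from the methyl group to give 7-methyl-1,4-dioxaspiro[4.4]nonan-6-one F1. TBSOTf and Et3N in CH2Cl2 convert its only enolisable side into tert-butyldimethyl[(7-methyl-1,4-dioxaspiro[4.4]non-6-en-6-yl)oxy]silane F2. CHBr3 and KOtBu in pentane at −30 °C give 6,6-dibromo-1-[(tert-butyldimethylsilyl)oxy]-5-methylspiro[bicyclo[3.1.0]hexane-2,2'-[1,3]dioxolane] F3. Bu4NF in THF at 0 °C removes the silyl group, and the cyclopropanolate opens with loss of bromide directly to 8, where the route is rejoined.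

Step 2 is next. Me3SiOTf may re-ionise the product, an allylic ketal beside an enol ether, leading to elimination or oligomerisation. The hindered cross-conjugated cyclopentenone may also ketalise incompletely, and the ketal may hydrolyse during isolation. The fallback avoids the ketal altogether by carrying the masked carbon at the alcohol oxidation level, at the price of a later oxidation. It sets out from 3. iBu2AlH in CH2Cl2 at −78 °C reduces the carbonyl to 2-methoxy-3-methylcyclopent-2-en-1-ol F4. TBSCl and imidazole in DMF give tert-butyl[(2-methoxy-3-methylcyclopent-2-en-1-yl)oxy]dimethylsilane F5. The carbene conditions of step 3 give tert-butyl[(6,6-dibromo-1-methoxy-5-methylbicyclo[3.1.0]hexan-2-yl)oxy]dimethylsilane F6, with the carbene expected anti to the silyloxy group. The same buffered work-up opens and hydrolyses it to 2-bromo-6-[(tert-butyldimethylsilyl)oxy]-3-methylcyclohex-2-en-1-one F7. HF·pyridine in THF frees 2-bromo-6-hydroxy-3-methylcyclohex-2-en-1-one F8. Swern oxidation ((COCl)2, DMSO, Et3N, −78 °C) gives 3-bromo-4-methylcyclohex-3-ene-1,2-dione F9, which should tautomerise in the amine-containing mixture to 12, where the route is rejoined before the bromination.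

Step 4 is third. Ionisation of a ketal whose cation sits next to a carbonyl is slow, so prolonged heating with acid may allow intermolecular etherification through the pendant alcohol or partial hydrolysis by adventitious water. The fallback replaces the Brønsted-acid isomerisation and separate ether cleavage by a single Lewis-acid dealkylation. It sets out from 8. BBr3 (4 equiv) in CH2Cl2 from −78 to 25 °C opens the dioxolane at boron and dealkylates any aryl ether that forms after aromatisation, so that all branches converge on borate 11. Water then gives 12, where the route is rejoined. No compound outside the compound list is made (F0).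

**Further compounds**

F1 | step 3 | 7-methyl-1,4-dioxaspiro[4.4]nonan-6-one (racemic) | CC1CCC2(OCCO2)C1=O
F2 | step 3 | tert-butyldimethyl[(7-methyl-1,4-dioxaspiro[4.4]non-6-en-6-yl)oxy]silane | CC1=C(O[Si](C)(C)C(C)(C)C)C2(CC1)OCCO2
F3 | step 3 | 6,6-dibromo-1-[(tert-butyldimethylsilyl)oxy]-5-methylspiro[bicyclo[3.1.0]hexane-2,2'-[1,3]dioxolane] (racemic, cis-fused) | CC(C)(C)[Si](C)(C)O[C@]12C(Br)(Br)[C@@]1(C)CCC23OCCO3
F4 | step 2 | 2-methoxy-3-methylcyclopent-2-en-1-ol (racemic) | COC1=C(C)CCC1O
F5 | step 2 | tert-butyl[(2-methoxy-3-methylcyclopent-2-en-1-yl)oxy]dimethylsilane (racemic) | COC1=C(C)CCC1O[Si](C)(C)C(C)(C)C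
F6 | step 2 | tert-butyl[(6,6-dibromo-1-methoxy-5-methylbicyclo[3.1.0]hexan-2-yl)oxy]dimethylsilane (racemic, cyclopropane anti to the silyloxy group) | CO[C@]12C(Br)(Br)[C@@]1(C)CC[C@@H]2O[Si](C)(C)C(C)(C)C
F7 | step 2 | 2-bromo-6-[(tert-butyldimethylsilyl)oxy]-3-methylcyclohex-2-en-1-one (racemic) | CC1=C(Br)C(=O)C(O[Si](C)(C)C(C)(C)C)CC1
F8 | step 2 | 2-bromo-6-hydroxy-3-methylcyclohex-2-en-1-one (racemic) | CC1=C(Br)C(=O)C(O)CC1
F9 | step 2 | 3-bromo-4-methylcyclohex-3-ene-1,2-dione | CC1=C(Br)C(=O)C(=O)CC1
F0 | step 4 | none | none
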